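**A direct plan and its weak points**

A direct plan would make the hydroxyacetophenone A1 by C-acylation, join it by SNAr to the fluoroacetophenone A2 to give the diaryl ether diketone A3, methylenate both ketones to the bis(isopropenyl) phenol A4, and finish with a twofold copper hydride hydro-prenylation of A4 that sets both stereocentres.
- The closing twofold enantioselective hydro-prenylation would be the weakest step: a reaction type without precedent would have to set both remote benzylic centres last, on the finished core, and every miss would give the S,R diastereomer, which could hardly be separated.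
- The double Wittig methylenation of A3 would be weak: one ketone sits next to a phenoxide, is deactivated and enolisable, and A4 would be an acid-sensitive 2-isopropenylphenol.
- The chain build-up on the preformed ether would be weak as a plan: both C8 side chains would be grown in instalments (acetyl, methylene, prenyl), so most steps would only adjust carbon chains on the core, and the SNAr would rely on one ortho-acetyl group and an air-sensitive hydroquinone.

**Retrosynthetic overview**

- The target is the ether dimer of (S)-curcuphenol: ring B is a curcuphenol bound through its phenol oxygen, ring A a curcuphenol substituted at C4 (para to its OH, next to its ring CH3); the key disconnection is this O–C4 bond.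
- The bond would be formed last, by copper/O2 dehydrogenative coupling of two molecules of one monomer, as in the presumed biosynthesis: no halide, no protecting group, water as the only by-product.
- Both S centres would be set once, in the monomer, before the core exists: an enantioselective redox-relay Heck arylation of (Z)-pent-3-en-1-ol gives the benzylic CH(CH3) centre with the chain carbons in place; Wittig olefination and O-demethylation give (S)-curcuphenol.
- The two benzene rings are bought and the diaryl ether is made last, so there is no asymmetric step on the core, no ketone methylenation and no chain build-up on the ether.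

Key step: step 4

Assumption (chemistry): the pyridine-oxazoline ligand is taken as whichever enantiomer delivers the 4S aldehyde from the Z alkenol.

**Route**

Step 1
Reactants: 1 (2-methoxy-4-methylphenyl)boronic acid; 2 (Z)-pent-3-en-1-ol
Product: 3 (4S)-4-(2-methoxy-4-methylphenyl)pentanal
Conditions: Pd(MeCN)2(OTs)2 (6 mol%), Cu(OTf)2 (6 mol%), 4-tert-butyl-2-[5-(trifluoromethyl)pyridin-2-yl]-4,5-dihydrooxazole (13 mol%; the enantiomer that gives 3), 1 (3 equiv), 3 Å MS, DMF, O2 (1 atm), rt
Reagents that add atoms: none
Why: Enantioselective redox-relay oxidative Heck reaction: the aryl group of 1 passes to divalent palladium and adds syn across the alkene with aryl on C4, the carbon remote from the hydroxyl; the ligand fixes the alkene face in this migratory insertion, which sets the S centre; palladium then walks by β-hydride elimination and reinsertion to C1, where the alcohol is oxidised to the aldehyde, and O2 with Cu(OTf)2 returns zerovalent to divalent palladium.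

Step 2
Reactants: 3 (4S)-4-(2-methoxy-4-methylphenyl)pentanal
Product: 4 2-methoxy-4-methyl-1-[(2S)-6-methylhept-5-en-2-yl]benzene
Conditions: iPrPPh3I (1.5 equiv), nBuLi (1.4 equiv), THF, 0 °C; then 3, −78 °C → rt
Reagents that add atoms: isopropyltriphenylphosphonium iodide CC(C)[P+](c1ccccc1)(c1ccccc1)c1ccccc1.[I-]
Why: Wittig olefination with the non-stabilised isopropylidene ylide turns the aldehyde into the 2-methylprop-1-enyl chain end; the stereocentre is γ to the carbonyl and cannot be enolised.

Step 3
Reactants: 4 2-methoxy-4-methyl-1-[(2S)-6-methylhept-5-en-2-yl]benzene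
Product: 6 5-methyl-2-[(2S)-6-methylhept-5-en-2-yl]phenol ((S)-curcuphenol), via sodium phenolate 5 (not isolated)
Conditions: NaSEt (5 equiv), DMF, 140 °C; then 1 M HCl
Reagents that add atoms: none
Why: SN2 O-demethylation: ethanethiolate attacks the methyl carbon of the aryl methyl ether, a nucleophilic method that leaves the acid-sensitive trisubstituted alkene and the benzylic centre untouched.

Step 4
Reactants: 6 5-methyl-2-[(2S)-6-methylhept-5-en-2-yl]phenol (two molecules)
Product: 8 5-methyl-2-[(2S)-6-methylhept-5-en-2-yl]-4-{5-methyl-2-[(2S)-6-methylhept-5-en-2-yl]phenoxy}phenol, via 4-aryloxycyclohexadienone 7 (not isolated)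
Conditions: CuCl2(iPr3tacn) (5 mol%; iPr3tacn = 1,4,7-triisopropyl-1,4,7-triazacyclononane), 2,6-diphenylpyridine (0.5 equiv), toluene (1 M), 40 °C, O2 metered to about 0.08 equiv; then N2, aq. EDTA; unreacted 6 recovered and recycled
Reagents that add atoms: none
Why: The divalent copper phenoxide of 6 is in equilibrium with a phenoxyl radical held on monovalent copper; its oxygen bonds to C4 of a second molecule of 6 (para to OH, the free ring carbon of highest spin density) to give the 4-aryloxycyclohexa-2,5-dienone 7, which tautomerises to the phenol 8, while O2 returns monovalent to divalent copper and ends as water. The closest known reaction type is the aerobic copper–amine oxidative C–O coupling of 2,6- and 2,5-dialkylphenols to 4-aryloxyphenols and poly(phenylene oxide)s, which with this triazacyclononane copper catalyst joins 2,5-dimethylphenol, the ring model of 6, head to tail through O and C4. No ring is closed and no lasting stereocentre is formed (the sp3 C4 of 7 is lost on tautomerisation); both S centres lie at least three bonds from the reacting atoms and are carried through, and because a stray R monomer would end mostly in the S,R diastereomer, the S,S/R,R ratio of 8 should exceed that of 6. The step needs O–C4 coupling over C–C and O–C6 coupling: C2 is blocked by the side chain, C6 lies between OH and CH3, C4 has one ortho neighbour only, and the bulky ligand keeps the radical on copper, which disfavours the C–C modes of free phenoxyl radicals. It must also stop at the dimer, whose phenol is oxidised more easily than 6: O2 is therefore metered to about one third conversion, higher ethers should be cut back to 8 by quinone-ketal redistribution with the excess of 6, and unreacted 6 is recycled.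

**Compound list**

1 | (2-methoxy-4-methylphenyl)boronic acid | COc1cc(C)ccc1B(O)O | starting material
2 | (Z)-pent-3-en-1-ol | C/C=C\CCO | starting material
3 | (4S)-4-(2-methoxy-4-methylphenyl)pentanal | O=CCC[C@H](C)c1ccc(C)cc1OC | intermediate
4 | 2-methoxy-4-methyl-1-[(2S)-6-methylhept-5-en-2-yl]benzene | CC(C)=CCC[C@H](C)c1ccc(C)cc1OC | intermediate
5 | sodium 5-methyl-2-[(2S)-6-methylhept-5-en-2-yl]phenolate | CC(C)=CCC[C@H](C)c1ccc(C)cc1[O-].[Na+] | intermediate
6 | 5-methyl-2-[(2S)-6-methylhept-5-en-2-yl]phenol ((S)-curcuphenol) | CC(C)=CCC[C@H](C)c1ccc(C)cc1O | intermediate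
7 | 5-methyl-2-[(2S)-6-methylhept-5-en-2-yl]-4-{5-methyl-2-[(2S)-6-methylhept-5-en-2-yl]phenoxy}cyclohexa-2,5-dien-1-one (ring C4 configuration not defined, transient) | CC(C)=CCC[C@H](C)C1=CC(Oc2cc(C)ccc2[C@@H](C)CCC=C(C)C)C(C)=CC1=O | intermediate
8 | 5-methyl-2-[(2S)-6-methylhept-5-en-2-yl]-4-{5-methyl-2-[(2S)-6-methylhept-5-en-2-yl]phenoxy}phenol (CNP0354307.1) | CC(C)=CCC[C@H](C)c1cc(Oc2cc(C)ccc2[C@@H](C)CCC=C(C)C)c(C)cc1O | target

**Step count and risks**

Total step count: 4. Longest linear sequence: 4 steps (1 → 3 → 4 → 6 → 8; both halves of 8 come from the same batch of 6).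

Steps most likely to fail, riskiest first:

1. Step 4. The coupling could run through carbon instead of oxygen (biphenols) or at C6, and the dimer could be oxidised on to higher ethers because its phenol is more electron-rich than that of 6. The fallback sets out from 6 and comes back at 8, and it fixes the roles of the two rings by polarity. Compound 6 would be iodinated para to the hydroxyl (I2, morpholine, CH2Cl2, 0 °C) to 4-iodo-5-methyl-2-[(2S)-6-methylhept-5-en-2-yl]phenol F1. F1 would be protected (MOMCl, iPr2NEt, CH2Cl2) as 1-iodo-4-(methoxymethoxy)-2-methyl-5-[(2S)-6-methylhept-5-en-2-yl]benzene F2. An Ullmann ether synthesis of F2 with a second portion of 6 (CuI, picolinic acid, K3PO4, DMSO, 90 °C) would give 1-(methoxymethoxy)-5-methyl-2-[(2S)-6-methylhept-5-en-2-yl]-4-{5-methyl-2-[(2S)-6-methylhept-5-en-2-yl]phenoxy}benzene F3. Dilute HCl in MeOH at rt would then free 8. The aryl iodide can only become ring A and the phenoxide only ring B, so neither C–C coupling nor chain growth is possible.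

2. Step 1. The aryl group could add to C3 instead of C4, the ortho-methoxy group could lower the facial selectivity of the insertion, and the electron-rich boronic acid could be lost by protodeboronation or homocoupling under O2. The fallback sets out from 1 and comes back at 4. Compound 1 would be added to ethyl (E)-crotonate in a rhodium-catalysed asymmetric 1,4-addition (Hayashi–Miyaura reaction; Rh(acac)(C2H4)2, (R)-BINAP, dioxane/H2O, 100 °C; the BINAP enantiomer is the one that gives the S product) to give ethyl (3S)-3-(2-methoxy-4-methylphenyl)butanoate F4. Reduction (LiAlH4, THF) would give (3S)-3-(2-methoxy-4-methylphenyl)butan-1-ol F5. I2, PPh3 and imidazole would give 1-[(2S)-4-iodobutan-2-yl]-2-methoxy-4-methylbenzene F6. Copper-catalysed coupling of F6 with (2-methylprop-1-en-1-yl)magnesium bromide (CuI cat., THF, 0 °C) would give 4.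

3. Step 2. The hindered, strongly basic ylide could enolise the aldehyde (self-aldol) and leave the olefination incomplete. The fallback sets out from 3 and comes back at 4, and it makes the trisubstituted alkene by metathesis instead. Compound 3 would be methylenated (Ph3PCH3Br, KOtBu, THF, 0 °C) to 1-[(2S)-hex-5-en-2-yl]-2-methoxy-4-methylbenzene F7. Cross-metathesis of F7 with 2-methylbut-2-ene (second-generation Grubbs catalyst, CH2Cl2, 40 °C) would give 4.

**Further compounds**

F1 | step 4 | 4-iodo-5-methyl-2-[(2S)-6-methylhept-5-en-2-yl]phenol | CC(C)=CCC[C@H](C)c1cc(I)c(C)cc1O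
F2 | step 4 | 1-iodo-4-(methoxymethoxy)-2-methyl-5-[(2S)-6-methylhept-5-en-2-yl]benzene | CC(C)=CCC[C@H](C)c1cc(I)c(C)cc1OCOC
F3 | step 4 | 1-(methoxymethoxy)-5-methyl-2-[(2S)-6-methylhept-5-en-2-yl]-4-{5-methyl-2-[(2S)-6-methylhept-5-en-2-yl]phenoxy}benzene | CC(C)=CCC[C@H](C)c1cc(Oc2cc(C)ccc2[C@@H](C)CCC=C(C)C)c(C)cc1OCOC
F4 | step 1 | ethyl (3S)-3-(2-methoxy-4-methylphenyl)butanoate | CCOC(=O)C[C@H](C)c1ccc(C)cc1OC
F5 | step 1 | (3S)-3-(2-methoxy-4-methylphenyl)butan-1-ol | OCC[C@H](C)c1ccc(C)cc1OC
F6 | step 1 | 1-[(2S)-4-iodobutan-2-yl]-2-methoxy-4-methylbenzene | ICC[C@H](C)c1ccc(C)cc1OC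
F7 | step 2 | 1-[(2S)-hex-5-en-2-yl]-2-methoxy-4-methylbenzene | C=CCC[C@H](C)c1ccc(C)cc1OC
A1 | direct plan | 1-(2,5-dihydroxy-4-methylphenyl)ethanone | CC(=O)c1cc(O)c(C)cc1O
A2 | direct plan | 1-(2-fluoro-4-methylphenyl)ethanone | CC(=O)c1ccc(C)cc1F
A3 | direct plan | 1-[5-(2-acetyl-5-methylphenoxy)-2-hydroxy-4-methylphenyl]ethanone | CC(=O)c1cc(Oc2cc(C)ccc2C(C)=O)c(C)cc1O
A4 | direct plan | 5-methyl-4-[5-methyl-2-(prop-1-en-2-yl)phenoxy]-2-(prop-1-en-2-yl)phenol | CC(=C)c1cc(Oc2cc(C)ccc2C(C)=C)c(C)cc1O
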